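The plan cuts C1'–C2' in the substituted ring (C1'–C4', C4a', C8a') of the naphthalene. It uses three features of that ring. C1', where both arenes meet, maps onto a diaryl ketone carbonyl. The 2'-methyl group is read as a reduced formyl group. The 4'-oxygen is read as a former ketone. In one operation a chiral pyrrolidine catalyst forms the aldehyde enamine, C2' adds to C1', water leaves and the C4' ketone enolises. Ring and C7–C1' axis therefore arise together, with O-4' free beside protected O-5'. The precursor is a 4-aryl-4-oxobutanal whose aryl ring bears an ortho isoquinoline-7-carbonyl group. Its crowded C7–C1' bond comes from an earlier aryllithium–aldehyde addition.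

Key step: step 11

Assumption: the SMILES string is taken as binding for the constitution (4'-OMe, free 5'-OH and 8-OH); it does not encode the axis, which is taken as M, and the route is written for whichever of the two equally available catalyst antipodes leads to it.

Design points:
- **O-8 protection.** O-8 stays benzylated until the formyl carbon has reached the bromomethyl level. A free 8-OH beside a 2'-formyl group could bridge to a lactol, which would open a low-barrier path for rotation about the axis.
- **Late release of the keto aldehyde.** It is released last, by a neutral alkene cleavage, and used at once. A 1,4-dicarbonyl unit beside a second ketone is sensitive to acid (furan formation) and to base (five-membered aldol closure).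
- **Self-protection in the coupling.** The side-chain carbinol protects itself as its lithium alkoxide, which saves a silylation and a desilylation.
- **Isoquinoline construction.** The isoquinoline comes from an ortho-alkynyl aryl ketone and ammonia and is formylated at C7 through its magnesium phenoxide. No C–H annulation and no metalation of a 1-methylisoquinoline is needed.
- **Combined final cleavage.** The C–Br bond and both benzyl ethers are cleaved in one hydrogenolysis.
- **Axis descriptor.** With CHO, CH2OH or CH2Br at C2', C2' outranks C8a' and the wanted spatial arrangement is called P. With CH3 the ranking reverses and the same arrangement is called M.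

Step 1
Reactants: 1 1-(2,6-dihydroxyphenyl)ethanone
Product: 2 2-acetyl-3-hydroxyphenyl trifluoromethanesulfonate
Conditions: Tf2O (1.0 equiv), pyridine, CH2Cl2, −78 → 0 °C
Reagents that add atoms: trifluoromethanesulfonic anhydride, O=S(=O)(OS(=O)(=O)C(F)(F)F)C(F)(F)F
Why: Phenol O-sulfonylation; after the first triflation the remaining hydroxyl is held in a hydrogen bond to the acetyl oxygen on a deactivated ring, so one equivalent of anhydride at low temperature should stop at the monotriflate.

Step 2
Reactants: 2 2-acetyl-3-hydroxyphenyl trifluoromethanesulfonate; 3 propyne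
Product: 4 1-[2-hydroxy-6-(prop-1-yn-1-yl)phenyl]ethanone
Conditions: PdCl2(PPh3)2 (3 mol%), CuI (6 mol%), Et3N, DMF, sealed tube, 50 °C
Reagents that add atoms: none
Why: Sonogashira coupling; the triflate lies ortho to the electron-withdrawing acetyl group and should add oxidatively to zerovalent palladium with ease, while the meta-placed free phenol takes no part.

Step 3
Reactants: 4 1-[2-hydroxy-6-(prop-1-yn-1-yl)phenyl]ethanone
Product: 6 1,3-dimethylisoquinolin-8-ol, via ketimine 5 (not isolated)
Conditions: NH3 (7 M in MeOH), sealed tube, 110 °C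
Reagents that add atoms: ammonia, N
Why: Imination followed by 6-endo-dig hydroamination (ammonia annulation of an ortho-alkynylaryl ketone); the hydrogen-bond-stabilised ketimine adds through nitrogen to the methyl-bearing alkyne carbon, and aromatisation to the isoquinoline makes the closure irreversible.

Step 4
Reactants: 6 1,3-dimethylisoquinolin-8-ol
Product: 7 8-hydroxy-1,3-dimethylisoquinoline-7-carbaldehyde
Conditions: MgCl2 (3 equiv), Et3N (4 equiv), (CH2O)n (6 equiv), MeCN, reflux; then 1 M HCl to pH 6–7
Reagents that add atoms: paraformaldehyde (as formaldehyde), C=O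
Why: Casnati–Skattebøl ortho-formylation; the magnesium phenoxide delivers formaldehyde within its coordination sphere to the only free ortho position C7 (the other ortho carbon is the ring fusion C8a), and a second formaldehyde takes up hydride from the hydroxymethyl stage.

Step 5
Reactants: 7 8-hydroxy-1,3-dimethylisoquinoline-7-carbaldehyde
Product: 8 8-(benzyloxy)-1,3-dimethylisoquinoline-7-carbaldehyde
Conditions: BnBr (1.1 equiv), K2CO3, DMF, 40 °C
Reagents that add atoms: benzyl bromide, BrCc1ccccc1
Why: Williamson ether synthesis; the phenoxide is far more nucleophilic than the ring nitrogen, which is flanked by two methyl groups, so O-benzylation should prevail.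

Step 6
Reactants: 9 2-bromo-6-hydroxybenzaldehyde
Product: 10 2-(benzyloxy)-6-bromobenzaldehyde
Conditions: BnBr (1.1 equiv), K2CO3, DMF, 20 °C
Reagents that add atoms: benzyl bromide, BrCc1ccccc1
Why: Williamson ether synthesis on an acidic salicylaldehyde-type phenol with no competing nucleophile in the molecule.

Step 7
Reactants: 10 2-(benzyloxy)-6-bromobenzaldehyde; 11 but-3-en-1-ylmagnesium bromide (0.5 M in THF)
Product: 12 1-[2-(benzyloxy)-6-bromophenyl]pent-4-en-1-ol (racemic)
Conditions: THF, −78 → 0 °C; aq NH4Cl
Reagents that add atoms: none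
Why: Grignard 1,2-addition to a non-enolisable aldehyde at a temperature at which bromine–magnesium exchange does not compete; the new carbinol centre is racemic and is erased in step 9.

Step 8
Reactants: 12 1-[2-(benzyloxy)-6-bromophenyl]pent-4-en-1-ol (1.2 equiv); 8 8-(benzyloxy)-1,3-dimethylisoquinoline-7-carbaldehyde
Product: 14 1-{2-(benzyloxy)-6-[[8-(benzyloxy)-1,3-dimethylisoquinolin-7-yl](hydroxy)methyl]phenyl}pent-4-en-1-ol (mixture of diastereomers), via dilithio species 13 (not isolated)
Conditions: n-BuLi (2.0 equiv per 12), THF, −78 °C; then 8, −78 → −20 °C; aq NH4Cl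
Reagents that add atoms: none
Why: O-deprotonation and bromine–lithium exchange (the established dilithiation of 2-bromobenzyl alcohols) give an alkoxide-protected aryllithium that should add 1,2 to the aldehyde faster than it deprotonates the C1 methyl group; both carbinol centres form without control and are erased in step 9.

Step 9
Reactants: 14 1-{2-(benzyloxy)-6-[[8-(benzyloxy)-1,3-dimethylisoquinolin-7-yl](hydroxy)methyl]phenyl}pent-4-en-1-ol
Product: 15 1-{2-(benzyloxy)-6-[8-(benzyloxy)-1,3-dimethylisoquinoline-7-carbonyl]phenyl}pent-4-en-1-one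
Conditions: IBX (2-iodoxybenzoic acid, 3 equiv), DMSO, 20 °C
Reagents that add atoms: none
Why: Hypervalent-iodine oxidation of both benzylic carbinols in one operation under near-neutral conditions that spare the alkene, the benzyl ethers and the ring nitrogen; any hemiketal formed after the first oxidation stays in equilibrium with the open hydroxy ketone and is drained by the second.

Step 10
Reactants: 15 1-{2-(benzyloxy)-6-[8-(benzyloxy)-1,3-dimethylisoquinoline-7-carbonyl]phenyl}pent-4-en-1-one
Product: 17 4-{2-(benzyloxy)-6-[8-(benzyloxy)-1,3-dimethylisoquinoline-7-carbonyl]phenyl}-4-oxobutanal, via vicinal diol 16 (not isolated)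
Conditions: OsO4 (2 mol%), NaIO4 (4 equiv), 2,6-lutidine (2 equiv), dioxane/H2O 3:1, 20 °C; short silica plug, used at once
Reagents that add atoms: osmium tetroxide, O=[Os](=O)(=O)=O; sodium periodate, [Na+].[O-]I(=O)(=O)=O
Why: Lemieux–Johnson oxidation; catalytic dihydroxylation of the only alkene and periodate cleavage in the same flask release the aldehyde without acid or strong base, so neither furan formation nor premature aldol closure should occur.

Step 11
Reactants: 17 4-{2-(benzyloxy)-6-[8-(benzyloxy)-1,3-dimethylisoquinoline-7-carbonyl]phenyl}-4-oxobutanal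
Product: 21 (P)-5-(benzyloxy)-1-[8-(benzyloxy)-1,3-dimethylisoquinolin-7-yl]-4-hydroxynaphthalene-2-carbaldehyde, via enamine 18 (not isolated), via aldol carbinol 19 (not isolated), via keto tautomer 20 (not isolated)
Conditions: 5-(pyrrolidin-2-yl)-1H-tetrazole (20 mol%, antipode chosen for the wanted atropisomer 21), CHCl3 (0.02 M), 20 °C
Reagents that add atoms: none
Why: Proposed new method: the secondary amine condenses with the aldehyde of 17 to give enamine 18, whose nucleophilic carbon C2' adds to the diaryl ketone C1' while the tetrazole N–H activates that carbonyl, giving carbinol 19; water is then lost through the enamine/iminium manifold to give 20, whose doubly activated C3' methylene lets the C4' ketone enolise to the aromatic naphthol 21 with release of the catalyst. The closest known reaction type is the amine-catalysed atroposelective arene-forming aldol condensation of ortho-aroylaryl β,γ-unsaturated aldehydes, in which an alkene rather than a ketone supplies the last double bond; here a plain enamine replaces the dienamine, which should raise nucleophilicity, and aromatisation remains the driving force. The one new ring (C1', C2', C3', C4', C4a', C8a') closes in the 6-(enolexo)-exo-trig mode. No stereocentre survives: the transient centres C1' and C2' of 19 are set by the catalyst, which selects the ketone face and the rotamer of the isoquinolinyl group, and their configuration passes to the C7–C1' axis as water leaves (centre-to-axis transfer), after which 8-OBn (buttressed by the C1 methyl group), the formyl group and the peri C8'–H block rotation. The step needs C2' rather than C3' as the nucleophile, which the substrate secures because C1' has no α-hydrogen, the doubly ortho-flanked C4' aryl ketone forms an enamine far more slowly than the unhindered aldehyde, and no base able to enolise C4' is present; any five-membered (hydroxyindanone) adduct can also revert, whereas the six-membered path ends in an arene. The ring nitrogen is a weaker base than the catalyst's pyrrolidine and should not strip it of its proton, and high dilution suppresses intermolecular aldol reaction.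

Step 12
Reactants: 21 (P)-5-(benzyloxy)-1-[8-(benzyloxy)-1,3-dimethylisoquinolin-7-yl]-4-hydroxynaphthalene-2-carbaldehyde
Product: 22 (P)-5-(benzyloxy)-1-[8-(benzyloxy)-1,3-dimethylisoquinolin-7-yl]-4-methoxynaphthalene-2-carbaldehyde
Conditions: MeI (1.1 equiv), K2CO3, DMF, 20 °C
Reagents that add atoms: iodomethane, CI
Why: Williamson O-methylation of the only free hydroxyl, which the key step has already differentiated from O-5'; the naphthoxide should outrun the hindered ring nitrogen, and the axis is not stressed at room temperature.

Step 13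
Reactants: 22 (P)-5-(benzyloxy)-1-[8-(benzyloxy)-1,3-dimethylisoquinolin-7-yl]-4-methoxynaphthalene-2-carbaldehyde
Product: 23 (P)-{5-(benzyloxy)-1-[8-(benzyloxy)-1,3-dimethylisoquinolin-7-yl]-4-methoxynaphthalen-2-yl}methanol
Conditions: NaBH4, THF/MeOH, 0 °C; H2O
Reagents that add atoms: none
Why: Borohydride reduction of an aryl aldehyde, which touches no other group and replaces the flat formyl group by a bulkier tetrahedral ortho substituent, so the axis should become more stable.

Step 14
Reactants: 23 (P)-{5-(benzyloxy)-1-[8-(benzyloxy)-1,3-dimethylisoquinolin-7-yl]-4-methoxynaphthalen-2-yl}methanol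
Product: 24 (P)-8-(benzyloxy)-7-[5-(benzyloxy)-2-(bromomethyl)-4-methoxynaphthalen-1-yl]-1,3-dimethylisoquinoline
Conditions: CBr4 (1.3 equiv), PPh3 (1.3 equiv), CH2Cl2, 0 °C; used without storage
Reagents that add atoms: tetrabromomethane, BrC(Br)(Br)Br
Why: Appel reaction; bromide displaces the alkoxyphosphonium group at the primary benzylic carbon under neutral conditions, and the methyl-flanked ring nitrogen should be slow to self-alkylate when the bromide is used directly.

Step 15
Reactants: 24 (P)-8-(benzyloxy)-7-[5-(benzyloxy)-2-(bromomethyl)-4-methoxynaphthalen-1-yl]-1,3-dimethylisoquinoline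
Product: 25 (M)-7-(5-hydroxy-4-methoxy-2-methylnaphthalen-1-yl)-1,3-dimethylisoquinolin-8-ol (target)
Conditions: H2 (1 atm), Pd/C (10 wt%), NaOAc (1.5 equiv), EtOAc/MeOH 4:1, 20 °C
Reagents that add atoms: none
Why: Catalytic hydrogenolysis cleaves the benzylic C–Br bond and both aryl benzyl ethers in one operation while the naphthalene and isoquinoline rings resist reduction at one atmosphere; 8-OH is freed only when no formyl group remains, and the descriptor changes from P to M for ranking reasons alone.

Compound list
1 | 1-(2,6-dihydroxyphenyl)ethanone | CC(=O)c1c(O)cccc1O | starting material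
2 | 2-acetyl-3-hydroxyphenyl trifluoromethanesulfonate | CC(=O)c1c(O)cccc1OS(=O)(=O)C(F)(F)F | intermediate
3 | propyne | CC#C | starting material
4 | 1-[2-hydroxy-6-(prop-1-yn-1-yl)phenyl]ethanone | CC#Cc1cccc(O)c1C(C)=O | intermediate
5 | 2-(1-iminoethyl)-3-(prop-1-yn-1-yl)phenol (ketimine, not isolated) | CC#Cc1cccc(O)c1C(C)=N | intermediate
6 | 1,3-dimethylisoquinolin-8-ol | Cc1cc2cccc(O)c2c(C)n1 | intermediate
7 | 8-hydroxy-1,3-dimethylisoquinoline-7-carbaldehyde | Cc1cc2ccc(C=O)c(O)c2c(C)n1 | intermediate
8 | 8-(benzyloxy)-1,3-dimethylisoquinoline-7-carbaldehyde | Cc1cc2ccc(C=O)c(OCc3ccccc3)c2c(C)n1 | intermediate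
9 | 2-bromo-6-hydroxybenzaldehyde | O=Cc1c(O)cccc1Br | starting material
10 | 2-(benzyloxy)-6-bromobenzaldehyde | O=Cc1c(OCc2ccccc2)cccc1Br | intermediate
11 | but-3-en-1-ylmagnesium bromide | C=CCC[Mg]Br | starting material
12 | 1-[2-(benzyloxy)-6-bromophenyl]pent-4-en-1-ol (racemic) | C=CCCC(O)c1c(OCc2ccccc2)cccc1Br | intermediate
13 | lithium 1-[2-(benzyloxy)-6-lithiophenyl]pent-4-en-1-olate (not isolated) | [Li]OC(CCC=C)c1c(OCc2ccccc2)cccc1[Li] | intermediate
14 | 1-{2-(benzyloxy)-6-[[8-(benzyloxy)-1,3-dimethylisoquinolin-7-yl](hydroxy)methyl]phenyl}pent-4-en-1-ol (diastereomer mixture, both centres uncontrolled) | C=CCCC(O)c1c(OCc2ccccc2)cccc1C(O)c1ccc2cc(C)nc(C)c2c1OCc1ccccc1 | intermediate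
15 | 1-{2-(benzyloxy)-6-[8-(benzyloxy)-1,3-dimethylisoquinoline-7-carbonyl]phenyl}pent-4-en-1-one | C=CCCC(=O)c1c(OCc2ccccc2)cccc1C(=O)c1ccc2cc(C)nc(C)c2c1OCc1ccccc1 | intermediate
16 | 1-{2-(benzyloxy)-6-[8-(benzyloxy)-1,3-dimethylisoquinoline-7-carbonyl]phenyl}-4,5-dihydroxypentan-1-one (racemic, not isolated) | OCC(O)CCC(=O)c1c(OCc2ccccc2)cccc1C(=O)c1ccc2cc(C)nc(C)c2c1OCc1ccccc1 | intermediate
17 | 4-{2-(benzyloxy)-6-[8-(benzyloxy)-1,3-dimethylisoquinoline-7-carbonyl]phenyl}-4-oxobutanal (key-step precursor) | O=CCCC(=O)c1c(OCc2ccccc2)cccc1C(=O)c1ccc2cc(C)nc(C)c2c1OCc1ccccc1 | intermediate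
18 | (E)-1-{2-(benzyloxy)-6-[8-(benzyloxy)-1,3-dimethylisoquinoline-7-carbonyl]phenyl}-4-[2-(1H-tetrazol-5-yl)pyrrolidin-1-yl]but-3-en-1-one (enamine, not isolated; hand of the catalyst not drawn) | O=C(C/C=C/N1CCCC1c1nnn[nH]1)c1c(OCc2ccccc2)cccc1C(=O)c1ccc2cc(C)nc(C)c2c1OCc1ccccc1 | intermediate
19 | 5-(benzyloxy)-1-[8-(benzyloxy)-1,3-dimethylisoquinolin-7-yl]-1-hydroxy-4-oxo-1,2,3,4-tetrahydronaphthalene-2-carbaldehyde (drawn as the free aldehyde, catalyst-bound in the flask; C1' and C2' set by the catalyst, not assigned, both erased; not isolated) | O=CC1CC(=O)c2c(OCc3ccccc3)cccc2C1(O)c1ccc2cc(C)nc(C)c2c1OCc1ccccc1 | intermediate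
20 | 5-(benzyloxy)-1-[8-(benzyloxy)-1,3-dimethylisoquinolin-7-yl]-4-oxo-3,4-dihydronaphthalene-2-carbaldehyde (keto tautomer, not isolated) | O=CC1=C(c2ccc3cc(C)nc(C)c3c2OCc2ccccc2)c2cccc(OCc3ccccc3)c2C(=O)C1 | intermediate
21 | (P)-5-(benzyloxy)-1-[8-(benzyloxy)-1,3-dimethylisoquinolin-7-yl]-4-hydroxynaphthalene-2-carbaldehyde (key-step product; axis not expressible in SMILES) | O=Cc1cc(O)c2c(OCc3ccccc3)cccc2c1-c1ccc2cc(C)nc(C)c2c1OCc1ccccc1 | intermediate
22 | (P)-5-(benzyloxy)-1-[8-(benzyloxy)-1,3-dimethylisoquinolin-7-yl]-4-methoxynaphthalene-2-carbaldehyde | COc1cc(C=O)c(-c2ccc3cc(C)nc(C)c3c2OCc2ccccc2)c2cccc(OCc3ccccc3)c12 | intermediate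
23 | (P)-{5-(benzyloxy)-1-[8-(benzyloxy)-1,3-dimethylisoquinolin-7-yl]-4-methoxynaphthalen-2-yl}methanol | COc1cc(CO)c(-c2ccc3cc(C)nc(C)c3c2OCc2ccccc2)c2cccc(OCc3ccccc3)c12 | intermediate
24 | (P)-8-(benzyloxy)-7-[5-(benzyloxy)-2-(bromomethyl)-4-methoxynaphthalen-1-yl]-1,3-dimethylisoquinoline | COc1cc(CBr)c(-c2ccc3cc(C)nc(C)c3c2OCc2ccccc2)c2cccc(OCc3ccccc3)c12 | intermediate
25 | (M)-7-(5-hydroxy-4-methoxy-2-methylnaphthalen-1-yl)-1,3-dimethylisoquinolin-8-ol | COc1cc(C)c(-c2ccc3cc(C)nc(C)c3c2O)c2cccc(O)c12 | target

Total step count: 15. Longest linear sequence: 13 (steps 1–5 and 8–15).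

Steps most likely to fail

1. **Step 11.**
   - What may go wrong: the catalyst's chirality may transfer poorly to the axis. The enamine may add slowly to the crowded, electron-rich diaryl ketone. Material may leak away through enolisation at C3' and five-membered closure.
   - Fallback: it sets out from 17 and returns at 23, and it moves axis control from the ring closure to a later dynamic kinetic resolution. Because the axis need not be controlled at closure, the ring is closed under forcing achiral conditions (pyrrolidine and AcOH, one equivalent each, toluene, 60 °C; a classical enamine aldol condensation). This gives the racemic naphthol aldehyde F1. F1 is O-methylated (MeI, K2CO3) to the racemic methyl ether F2. Pinnick oxidation (NaClO2, NaH2PO4, 2-methylbut-2-ene) gives the naphthoic acid F3. Hydrogenolysis (H2, Pd/C) gives the dihydroxy acid F4. Its carboxyl group is esterified by the neighbouring 8-OH (EDC·HCl, DMAP, dilute CH2Cl2) to the six-membered biaryl lactone F5. Bridged biaryl lactones of this kind are configurationally labile. Reductive ring cleavage with BH3·THF and a CBS oxazaborolidine therefore acts as a dynamic kinetic resolution and should give the axially enriched hydroxymethyl diphenol F6. Twofold phenol benzylation (BnBr, K2CO3, acetone) then gives 23.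

2. **Step 8.**
   - What may go wrong: halogen–metal exchange may stay incomplete on a poorly soluble alkoxide. Alternatively, a proton may transfer from the C1 methyl group of the aldehyde to the basic aryllithium in place of carbonyl addition.
   - Fallback: it sets out from 12 and returns at 14, and it replaces the dianion by a protected, non-basic organocerium nucleophile. Silylation (TBSCl, imidazole, DMF) gives the silyl ether F7. Bromine–lithium exchange (t-BuLi, 2 equiv, THF, −78 °C), transmetalation with anhydrous CeCl3 and addition of 8 give the monosilylated carbinol F8. Desilylation with TBAF in THF gives 14.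

3. **Step 4.**
   - What may go wrong: electrophilic attack may be sluggish on the electron-poor benzo ring of the azaarene. The activated C1 methyl group may also be hydroxymethylated.
   - Fallback: it sets out from 6 and returns at 8, and it installs the formyl carbon by halogen–metal exchange instead of electrophilic formylation. Amine-directed ortho-bromination (NBS, catalytic i-Pr2NH, CH2Cl2, 0 °C, the conditions that turn 1-naphthols into 2-bromo-1-naphthols) gives the bromophenol F9. Benzylation (BnBr, K2CO3, DMF) gives the bromo ether F10. Bromine–magnesium exchange with i-PrMgCl·LiCl in THF, which is too weakly basic to attack the C1 methyl group, followed by a DMF quench gives 8.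

Further compounds
F1 | step 11 | racemic 5-(benzyloxy)-1-[8-(benzyloxy)-1,3-dimethylisoquinolin-7-yl]-4-hydroxynaphthalene-2-carbaldehyde | O=Cc1cc(O)c2c(OCc3ccccc3)cccc2c1-c1ccc2cc(C)nc(C)c2c1OCc1ccccc1
F2 | step 11 | racemic 5-(benzyloxy)-1-[8-(benzyloxy)-1,3-dimethylisoquinolin-7-yl]-4-methoxynaphthalene-2-carbaldehyde | COc1cc(C=O)c(-c2ccc3cc(C)nc(C)c3c2OCc2ccccc2)c2cccc(OCc3ccccc3)c12
F3 | step 11 | racemic 5-(benzyloxy)-1-[8-(benzyloxy)-1,3-dimethylisoquinolin-7-yl]-4-methoxynaphthalene-2-carboxylic acid | COc1cc(C(=O)O)c(-c2ccc3cc(C)nc(C)c3c2OCc2ccccc2)c2cccc(OCc3ccccc3)c12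
F4 | step 11 | racemic 5-hydroxy-1-(8-hydroxy-1,3-dimethylisoquinolin-7-yl)-4-methoxynaphthalene-2-carboxylic acid | COc1cc(C(=O)O)c(-c2ccc3cc(C)nc(C)c3c2O)c2cccc(O)c12
F5 | step 11 | six-membered biaryl lactone of F4 (2'-carboxyl esterified by O-8, 5'-OH free, axis labile) | COc1cc2C(=O)Oc3c(ccc4cc(C)nc(C)c34)-c2c2cccc(O)c12
F6 | step 11 | (P)-7-[5-hydroxy-2-(hydroxymethyl)-4-methoxynaphthalen-1-yl]-1,3-dimethylisoquinolin-8-ol | COc1cc(CO)c(-c2ccc3cc(C)nc(C)c3c2O)c2cccc(O)c12
F7 | step 8 | {1-[2-(benzyloxy)-6-bromophenyl]pent-4-en-1-yl}oxy(tert-butyl)dimethylsilane (racemic) | C=CCCC(O[Si](C)(C)C(C)(C)C)c1c(OCc2ccccc2)cccc1Br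
F8 | step 8 | [8-(benzyloxy)-1,3-dimethylisoquinolin-7-yl]{3-(benzyloxy)-2-[1-(tert-butyldimethylsilyloxy)pent-4-en-1-yl]phenyl}methanol (diastereomer mixture) | C=CCCC(O[Si](C)(C)C(C)(C)C)c1c(OCc2ccccc2)cccc1C(O)c1ccc2cc(C)nc(C)c2c1OCc1ccccc1
F9 | step 4 | 7-bromo-1,3-dimethylisoquinolin-8-ol | Cc1cc2ccc(Br)c(O)c2c(C)n1
F10 | step 4 | 8-(benzyloxy)-7-bromo-1,3-dimethylisoquinoline | Cc1cc2ccc(Br)c(OCc3ccccc3)c2c(C)n1
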